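**Strategy**

Ring C of each flavan unit, the central one included, is cut across O1–C2 and C3–C4. The cut exploits that O1 and C4 sit ortho on ring A (C8a, C4a) while C2 carries ring B: ring A with O1 and C4 becomes a salicylaldehyde, C2–C3 with ring B a cinnamaldehyde. In one amine-catalysed operation the phenol adds to C2 and the enamine closes C3 onto C4, giving a 2-aryl-2H-chromene-3-carbaldehyde with C2 set by the catalyst. The formyl group on C3 is a polarity switch that Baeyer–Villiger oxidation turns into the C3 oxygen. The derived benzylated epiafzelechin is used three times: as terminal unit and, after C4 oxidation, twice as electrophile.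

Key step: step 3

Remark: the 2R configuration of 7 is assigned from the usual shielding model for the (S)-configured catalyst (O1 enters opposite the diphenyl(silyloxy)methyl group); if the sense of induction were the opposite, the (R)-catalyst would be used with no other change. "4β" means trans to the C3 hydroxyl of these 2,3-cis units.

**Route**

Step 1
Reactants: 1 2,4,6-trihydroxybenzaldehyde
Product: 2 2,4-bis(benzyloxy)-6-hydroxybenzaldehyde
Conditions: BnBr (2.1 equiv), K2CO3 (2.1 equiv), DMF, 0 °C to rt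
Reagents that add atoms: benzyl bromide, BrCc1ccccc1
Why: Williamson etherification, in which the para hydroxyl and one ortho hydroxyl are alkylated while the remaining ortho hydroxyl, hydrogen-bonded to the formyl group, should stay free.

Step 2
Reactants: 3 4-(benzyloxy)benzaldehyde; 4 (triphenylphosphoranylidene)acetaldehyde
Product: 5 (E)-3-[4-(benzyloxy)phenyl]prop-2-enal
Conditions: toluene, 80 °C, 4 not in excess
Reagents that add atoms: none
Why: Wittig olefination with the stabilised formyl ylide, which should give the (E)-enal and stop at the mono-homologue.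

Step 3
Reactants: 2 2,4-bis(benzyloxy)-6-hydroxybenzaldehyde; 5 (E)-3-[4-(benzyloxy)phenyl]prop-2-enal
Product: 7 (2R)-5,7-bis(benzyloxy)-2-[4-(benzyloxy)phenyl]-2H-chromene-3-carbaldehyde, via aldol adduct 6 (not isolated)
Conditions: (S)-2-[diphenyl(trimethylsilyloxy)methyl]pyrrolidine (20 mol %), 2-nitrobenzoic acid (20 mol %), 4 Å MS, toluene, rt
Reagents that add atoms: none
Why: The secondary amine condenses with enal 5 to an (E)-iminium ion, the phenol oxygen of 2 (O1) adds to its β-carbon (C2), and the enamine so formed attacks the ortho formyl carbon (C4) through its α-carbon (C3); loss of water from aldol adduct 6 and hydrolysis return the catalyst and give the conjugated enal 7. This is the amine-catalysed oxa-Michael/aldol condensation domino of salicylaldehydes with cinnamaldehydes, a known route to 2-aryl-2H-chromene-3-carbaldehydes. The O1–C2 bond forms intermolecularly and ring C then closes at C3–C4 as a 6-(enolexo)-exo-trig aldol addition. C2 is the only stereocentre and is set by the catalyst, whose diphenyl(silyloxy)methyl group shields one face of the iminium ion so that O1 enters from the other, which should give 2R. The step needs enantioface selection at C2 and O-attack before C-attack; the single free hydroxyl of 2, ortho to the formyl group, fixes regiochemistry and ring size, and the acid co-catalyst speeds the dehydration that pulls the reversible oxa-Michael step forward.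

Step 4
Reactants: 7 (2R)-5,7-bis(benzyloxy)-2-[4-(benzyloxy)phenyl]-2H-chromene-3-carbaldehyde
Product: 9 (2R)-5,7-bis(benzyloxy)-2-[4-(benzyloxy)phenyl]chroman-3-one, via enol formate 8 (not isolated)
Conditions: H2O2 (30 %, 1.1 equiv), (2-O2NC6H4Se)2 (5 mol %), CH2Cl2, 0 °C to rt; then KHCO3, MeOH, 0 °C
Reagents that add atoms: hydrogen peroxide, OO
Why: Baeyer–Villiger oxidation of the enal by the perseleninic acid formed in the flask, in which the electron-rich alkenyl carbon C3 migrates to oxygen to give enol formate 8, and cold methanolysis frees the enol that ketonises by protonation at C4; no stereocentre is formed and C2 should survive the weakly basic conditions.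

Step 5
Reactants: 9 (2R)-5,7-bis(benzyloxy)-2-[4-(benzyloxy)phenyl]chroman-3-one
Product: 10 (2R,3R)-5,7-bis(benzyloxy)-2-[4-(benzyloxy)phenyl]chroman-3-ol (5,7,4'-tri-O-benzyl-(−)-epiafzelechin)
Conditions: LiBH(s-Bu)3 (L-Selectride), LiBr, THF, −78 °C; then H2O
Reagents that add atoms: none
Why: Diastereoselective ketone reduction, in which the bulky hydride attacks C3 from the face opposite the C2 aryl group and should give the axial, 2,3-cis alcohol (3R).

Step 6
Reactants: 10 5,7,4'-tri-O-benzyl-(−)-epiafzelechin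
Product: 11 5,7,4'-tri-O-benzyl-4β-(2-ethoxyethoxy)-(−)-epiafzelechin (2,3-cis, 3,4-trans)
Conditions: DDQ (2 equiv), 2-ethoxyethanol, CH2Cl2, rt
Reagents that add atoms: 2-ethoxyethanol, CCOCCO
Why: Benzylic oxidation by hydride abstraction with DDQ, in which the ring A oxygens stabilise the C4 cation and the alcohol traps it anti to the C3 hydroxyl and C2 aryl group to give the 4β ether.

Step 7
Reactants: 11 5,7,4'-tri-O-benzyl-4β-(2-ethoxyethoxy)-(−)-epiafzelechin (becomes the central unit); 10 5,7,4'-tri-O-benzyl-(−)-epiafzelechin (becomes the terminal unit)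
Product: 12 hexa-O-benzyl dimer, tri-O-benzyl-epiafzelechin-(4β→8)-tri-O-benzyl-epiafzelechin
Conditions: 10 (4 equiv, excess recovered), Me3SiOTf (0.2 equiv), CH2Cl2, −78 to −30 °C
Reagents that add atoms: none
Why: Lewis acid-promoted Friedel–Crafts alkylation (interflavan coupling), in which the ring A-stabilised C4 cation from 11 is attacked by C8 of 10, its most nucleophilic free position, from the β face anti to the C3 hydroxyl and C2 aryl group, which sets the 3,4-trans centre.

Step 8
Reactants: 11 5,7,4'-tri-O-benzyl-4β-(2-ethoxyethoxy)-(−)-epiafzelechin (becomes the upper unit); 12 hexa-O-benzyl dimer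
Product: 13 nona-O-benzyl trimer, tri-O-benzyl-epiafzelechin-(4β→8)-tri-O-benzyl-epiafzelechin-(4β→8)-tri-O-benzyl-epiafzelechin
Conditions: 12 (3 equiv, excess recovered), Me3SiOTf (0.2 equiv), CH2Cl2, −78 to −30 °C, slow addition of 11
Reagents that add atoms: none
Why: The same Friedel–Crafts coupling, in which the free C8 of the upper unit of 12 is the most accessible nucleophilic position and β attack on the cation again sets the 3,4-trans centre of the new unit.

Step 9
Reactants: 13 nona-O-benzyl trimer
Product: 14 epiafzelechin-(4β→8)-epiafzelechin-(4β→8)-epiafzelechin (target)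
Conditions: H2 (1 atm), Pd(OH)2/C, THF/MeOH/H2O, rt
Reagents that add atoms: none
Why: Hydrogenolysis of the nine benzyl aryl ethers, which should leave the secondary alcohols, the interflavan bonds and all stereocentres untouched.

**Compound list**

1 | 2,4,6-trihydroxybenzaldehyde | O=Cc1c(O)cc(O)cc1O | starting material
2 | 2,4-bis(benzyloxy)-6-hydroxybenzaldehyde | O=Cc1c(O)cc(OCc2ccccc2)cc1OCc1ccccc1 | intermediate
3 | 4-(benzyloxy)benzaldehyde | O=Cc1ccc(OCc2ccccc2)cc1 | starting material
4 | (triphenylphosphoranylidene)acetaldehyde | O=CC=P(c1ccccc1)(c1ccccc1)c1ccccc1 | starting material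
5 | (E)-3-[4-(benzyloxy)phenyl]prop-2-enal | O=C/C=C/c1ccc(OCc2ccccc2)cc1 | intermediate
6 | aldol adduct, 5,7-bis(benzyloxy)-2-[4-(benzyloxy)phenyl]-4-hydroxychroman-3-carbaldehyde, C2 configured as in 7, C3 and C4 unassigned (not isolated) | c1ccccc1COc1ccc([C@H]2Oc3cc(OCc4ccccc4)cc(OCc4ccccc4)c3C(O)C2C=O)cc1 | intermediate
7 | (2R)-5,7-bis(benzyloxy)-2-[4-(benzyloxy)phenyl]-2H-chromene-3-carbaldehyde | c1ccccc1COc1ccc([C@H]2Oc3cc(OCc4ccccc4)cc(OCc4ccccc4)c3C=C2C=O)cc1 | intermediate
8 | (2R)-5,7-bis(benzyloxy)-2-[4-(benzyloxy)phenyl]-2H-chromen-3-yl formate (not isolated) | c1ccccc1COc1ccc([C@H]2Oc3cc(OCc4ccccc4)cc(OCc4ccccc4)c3C=C2OC=O)cc1 | intermediate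
9 | (2R)-5,7-bis(benzyloxy)-2-[4-(benzyloxy)phenyl]chroman-3-one | c1ccccc1COc1ccc([C@H]2Oc3cc(OCc4ccccc4)cc(OCc4ccccc4)c3CC2=O)cc1 | intermediate
10 | (2R,3R)-5,7-bis(benzyloxy)-2-[4-(benzyloxy)phenyl]chroman-3-ol (5,7,4'-tri-O-benzyl-(−)-epiafzelechin) | c1ccccc1COc1ccc([C@H]2Oc3cc(OCc4ccccc4)cc(OCc4ccccc4)c3C[C@H]2O)cc1 | intermediate
11 | 5,7,4'-tri-O-benzyl-4β-(2-ethoxyethoxy)-(−)-epiafzelechin (2,3-cis, 3,4-trans) | c1ccccc1COc1ccc([C@H]2Oc3cc(OCc4ccccc4)cc(OCc4ccccc4)c3[C@H](OCCOCC)[C@H]2O)cc1 | intermediate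
12 | hexa-O-benzyl dimer, tri-O-benzyl-epiafzelechin-(4β→8)-tri-O-benzyl-epiafzelechin | c1ccccc1COc1ccc([C@H]2Oc3cc(OCc4ccccc4)cc(OCc4ccccc4)c3[C@H](c3c(OCc4ccccc4)cc(OCc4ccccc4)c4c3O[C@H](c3ccc(OCc5ccccc5)cc3)[C@H](O)C4)[C@H]2O)cc1 | intermediate
13 | nona-O-benzyl trimer, all-(4β→8)-linked tri-O-benzyl-epiafzelechin units | c1ccccc1COc1ccc([C@H]2Oc3c(c(OCc4ccccc4)cc(OCc4ccccc4)c3[C@H]3c4c(OCc5ccccc5)cc(OCc5ccccc5)cc4O[C@H](c4ccc(OCc5ccccc5)cc4)[C@@H]3O)[C@H](c3c(OCc4ccccc4)cc(OCc4ccccc4)c4c3O[C@H](c3ccc(OCc5ccccc5)cc3)[C@H](O)C4)[C@H]2O)cc1 | intermediate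
14 | epiafzelechin-(4β→8)-epiafzelechin-(4β→8)-epiafzelechin | Oc1ccc([C@H]2Oc3c(c(O)cc(O)c3[C@H]3c4c(O)cc(O)cc4O[C@H](c4ccc(O)cc4)[C@@H]3O)[C@H](c3c(O)cc(O)c4c3O[C@H](c3ccc(O)cc3)[C@H](O)C4)[C@H]2O)cc1 | target

**Count and risks**

Total step count: 9. Longest linear sequence: 8 steps (steps 1, 3, 4, 5, 6, 7, 8, 9).

Steps most likely to fail:

Step 3. The aldol closure onto the electron-rich, doubly ortho-substituted formyl group may be slow, and reversible oxa-Michael addition may erode the enantiomeric purity. Fallback, setting out from 2 and 5 and coming back at 10: the same condensation is run without asymmetric induction (pyrrolidine, benzoic acid, toluene, 60 °C) to give the racemic chromene aldehyde F1. Oxidation as in step 4 then gives the racemic ketone F2. Its C2 centre epimerises through the enolate, so a dynamic kinetic resolution by asymmetric hydrogenation (RuCl2[(S)-xylBINAP][(S)-DAIPEN] or its mirror image, KOt-Bu, H2, i-PrOH) should deliver 10 directly; stereocontrol then rests on the hydrogenation catalyst instead of the amine.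

Step 4. The peracid may over-oxidise the electron-rich enol formate or ring A, hydride may migrate instead of the alkenyl carbon, and C2 may lose configuration while the ketone is set free. Fallback, setting out from 7 and coming back at 9: Pinnick oxidation (NaClO2, NaH2PO4, 2-methylbut-2-ene, t-BuOH/H2O) gives the chromene carboxylic acid F3. Curtius rearrangement (diphenylphosphoryl azide, Et3N, t-BuOH, 80 °C) gives the Boc-enamine F4, and mild acid hydrolysis (aqueous oxalic acid, THF) of this enecarbamate gives 9.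

Step 8. The electrophile may condense with itself or attack C6 positions, giving higher oligomers and regioisomers that are hard to separate. Fallback, setting out from 11 and 12 and coming back at 14: 11 is first brominated at C8 (N-bromosuccinimide, CH2Cl2, −78 °C) to the capped electrophile F5, which can no longer act as a nucleophile. F5 and 12 are then coupled in equimolar amounts under the conditions of step 8 to the bromo trimer F6. Hydrogenolysis (H2, Pd(OH)2/C, Et3N, THF/MeOH) removes bromine and the benzyl groups together to give 14.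

**Further compounds**

F1 | step 3 | racemic 5,7-bis(benzyloxy)-2-[4-(benzyloxy)phenyl]-2H-chromene-3-carbaldehyde | O=CC1=Cc2c(OCc3ccccc3)cc(OCc3ccccc3)cc2OC1c1ccc(OCc2ccccc2)cc1
F2 | step 3 | racemic 5,7-bis(benzyloxy)-2-[4-(benzyloxy)phenyl]chroman-3-one | O=C1Cc2c(OCc3ccccc3)cc(OCc3ccccc3)cc2OC1c1ccc(OCc2ccccc2)cc1
F3 | step 4 | (2R)-5,7-bis(benzyloxy)-2-[4-(benzyloxy)phenyl]-2H-chromene-3-carboxylic acid | c1ccccc1COc1ccc([C@H]2Oc3cc(OCc4ccccc4)cc(OCc4ccccc4)c3C=C2C(O)=O)cc1
F4 | step 4 | tert-butyl N-[(2R)-5,7-bis(benzyloxy)-2-[4-(benzyloxy)phenyl]-2H-chromen-3-yl]carbamate | c1ccccc1COc1ccc([C@H]2Oc3cc(OCc4ccccc4)cc(OCc4ccccc4)c3C=C2NC(=O)OC(C)(C)C)cc1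
F5 | step 8 | 8-bromo-5,7,4'-tri-O-benzyl-4β-(2-ethoxyethoxy)-(−)-epiafzelechin | c1ccccc1COc1ccc([C@H]2Oc3c(Br)c(OCc4ccccc4)cc(OCc4ccccc4)c3[C@H](OCCOCC)[C@H]2O)cc1
F6 | step 8 | nona-O-benzyl trimer 13 carrying bromine at C8 of the upper unit | c1ccccc1COc1ccc([C@H]2Oc3c(c(OCc4ccccc4)cc(OCc4ccccc4)c3[C@H]3c4c(OCc5ccccc5)cc(OCc5ccccc5)c(Br)c4O[C@H](c4ccc(OCc5ccccc5)cc4)[C@@H]3O)[C@H](c3c(OCc4ccccc4)cc(OCc4ccccc4)c4c3O[C@H](c3ccc(OCc5ccccc5)cc3)[C@H](O)C4)[C@H]2O)cc1
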